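**Strategy (labdane numbering)**

- Retrosynthesis: the 8α-acetate and the C13 acid are read as an opened trans-fused δ-lactone (O8–C13), and C18 as an oxidised 4α-CH2OH. The C8–O, C9–C10 and C4–C5 bonds are then cut in one operation, and finally C11–C12.
- Enabling feature: C18 on C4 is equatorial and trans to the C10 methyl, which is where the E-terminal carbon of a farnesyl chain lands in a chair fold. O8 and the C9 propanoic chain are both equatorial on ring B, the result of anti addition of a ring carbon and a carboxyl oxygen across an E-alkene.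
- Forward: the C17 chain is joined first (ester enolate plus farnesyl bromide), its terminal E-methyl is hydroxylated and the allylic alkene epoxidised. Ring A, ring B and the lactone ring then close in that order in a single Lewis-acid cascade.
- Afterwards the surplus C3 hydroxyl is deleted, the lactone is reduced open so that O8 can be acetylated, and C13 and C18 are oxidised to the acids.
- Stereochemistry: the Sharpless epoxidation with L-(+)-diethyl tartrate sets the (S,S)-epoxide. C4 (inversion), C5, C10, C9 and C8 follow from chair–chair anti additions across the two E-alkenes, and no later step touches a stereocentre.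

Key step: step 5

Remark: the given SMILES corresponds to the normal labdane series (5α-H, 9α-H, 10β-CH3) with 8α-OAc, 8β-CH3, 4α-CO2H (called C18) and 4β-CH3 (C19); this numbering is used for all cyclised compounds.

**Route**

Step 1
Reactants: 1 (2E,6E)-farnesyl bromide; 2 tert-butyl acetate
Product: 3 tert-butyl (4E,8E)-5,9,13-trimethyltetradeca-4,8,12-trienoate (tert-butyl farnesylacetate)
Conditions: 2, LiN(iPr)2 (commercial solution), THF, −78 °C; then 1, DMPU, −78 °C to 0 °C
Reagents that add atoms: none
Why: SN2 alkylation of the lithium ester enolate at the primary allylic bromide is standard enolate chemistry and leaves both E-alkenes of the farnesyl unit untouched.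

Step 2
Reactants: 3 tert-butyl farnesylacetate
Product: 5 tert-butyl (4E,8E,12E)-14-hydroxy-5,9,13-trimethyltetradeca-4,8,12-trienoate, via terminal enal 4 (not isolated)
Conditions: SeO2 (cat.), t-BuOOH, salicylic acid (cat.), CH2Cl2, 0 °C to rt, stopped at partial conversion; then NaBH4, MeOH, 0 °C
Reagents that add atoms: tert-butyl hydroperoxide, CC(C)(C)OO (net source of the new oxygen, relayed by the SeO2 catalyst)
Why: Selenium dioxide allylic oxidation (ene reaction, then [2,3]-sigmatropic shift) should favour the most accessible terminal isopropylidene and functionalise its E-methyl, and the NaBH4 1,2-reduction returns the over-oxidised enal 4 to the same (12E)-alcohol.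

Step 3
Reactants: 5 terminal (12E)-allylic alcohol
Product: 6 tert-butyl (4E,8E,12S,13S)-12,13-epoxy-14-hydroxy-5,9,13-trimethyltetradeca-4,8-dienoate
Conditions: Ti(OiPr)4 (cat.), L-(+)-diethyl tartrate (cat.), t-BuOOH (decane), 4 Å molecular sieves, CH2Cl2, −20 °C
Reagents that add atoms: tert-butyl hydroperoxide, CC(C)(C)OO
Why: The Sharpless asymmetric epoxidation is directed by the allylic hydroxyl, so only the C12=C13 alkene reacts, and L-(+)-diethyl tartrate delivers oxygen to the face that gives the (12S,13S)-epoxide, as with other (E)-2-methylalk-2-en-1-ols.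

Step 4
Reactants: 6 (12S,13S)-epoxy alcohol
Product: 7 tert-butyl (4E,8E,12S,13S)-14-(tert-butyldimethylsilyloxy)-12,13-epoxy-5,9,13-trimethyltetradeca-4,8-dienoate
Conditions: TBSCl, imidazole, CH2Cl2, 0 °C to rt
Reagents that add atoms: tert-butyldimethylsilyl chloride, CC(C)(C)[Si](C)(C)Cl
Why: Routine silylation of a primary alcohol; a silyl ether is chosen because, unlike an ester, it offers no acyl oxygen that could trap the C4 cation in the next step.

Step 5
Reactants: 7 silyl-protected epoxy trienoate
Product: 8 18-(tert-butyldimethylsilyloxy)-3β-hydroxy-14,15,16-trinorlabdan-13,8α-olide (trans-decalin with 3β-OH, 4α-CH2OTBS, 4β-CH3, 5α-H, 8β-CH3, 9α-H, 10β-CH3; δ-lactone from O8α through the C13 carbonyl, C12 and C11 to C9)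
Conditions: MeAlCl2 (2.5 equiv), CH2Cl2 (dilute), −78 °C; aq. potassium sodium tartrate work-up
Reagents that add atoms: none
Why: MeAlCl2 activates the epoxide, the C5=C10 alkene attacks the tertiary C4 anti to the breaking C4–O bond, the C9=C8 alkene takes up the C10 cation, and the ester carbonyl oxygen captures the tertiary C8 cation to give a tert-butoxy oxocarbenium ion that sheds isobutene and leaves the lactone. The closest known reaction type is the Lewis-acid-promoted, epoxide-initiated cation–olefin polycyclisation of oxidosqualene-like epoxy polyenes, combined with the carboxyl termination known from acid-promoted cyclisations of homo- and bishomofarnesic acids to sclareolide- and ambreinolide-type lactones. Ring A closes 6-endo at the epoxide (C4–C5 bond), ring B closes 6-endo at the C9=C8 alkene (C10–C9 bond), and the lactone ring closes by 6-endo capture of C8 by the carbonyl oxygen across the same alkene (C8–O bond). C3 keeps the S configuration from step 3 and sits equatorial in the chair, C4 forms with inversion so that the E-CH2OTBS group becomes equatorial (α) and the Z-methyl axial (β), C5 and C10 arise by anti addition across the E-C5=C10 alkene, and C9 and C8 by anti addition across the E-C9=C8 alkene with oxygen entering C8 equatorially (α). The step needs opening at the tertiary epoxide carbon, an all-chair fold and oxygen capture instead of proton loss; these should be secured by the trisubstituted, Markovnikov-matched E-alkenes, the single epoxide configuration, the six-membered reach of the ester carbonyl with irreversible loss of isobutene, and the non-participating silyl ether at O18.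

Step 6
Reactants: 8 hydroxy lactone
Product: 9 18-(tert-butyldimethylsilyloxy)-3β-[(imidazol-1-ylcarbonothioyl)oxy]-14,15,16-trinorlabdan-13,8α-olide
Conditions: 1,1'-thiocarbonyldiimidazole, DMAP (cat.), toluene, 90 °C
Reagents that add atoms: 1,1'-thiocarbonyldiimidazole, S=C(n1ccnc1)n1ccnc1
Why: Thioacylation of the secondary 3β-alcohol (first half of the Barton–McCombie deoxygenation) runs under neutral, non-enolising conditions that should leave the lactone and the silyl ether alone.

Step 7
Reactants: 9 thiocarbonylimidazolide
Product: 10 18-(tert-butyldimethylsilyloxy)-14,15,16-trinorlabdan-13,8α-olide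
Conditions: Bu3SnH, AIBN (cat.), toluene, 110 °C
Reagents that add atoms: none
Why: In the Barton–McCombie radical deoxygenation the stannyl radical adds to C=S, β-scission releases the secondary C3 radical and the tin hydride reduces it, and since C3 becomes a methylene group no stereocentre is affected.

Step 8
Reactants: 10 3-deoxy lactone
Product: 11 18-(tert-butyldimethylsilyloxy)-14,15,16-trinorlabdane-8α,13-diol
Conditions: LiAlH4, THF, 0 °C to rt; H2O and aq. NaOH work-up
Reagents that add atoms: none
Why: Hydride reduction of the lactone frees the tertiary 8α-hydroxyl and gives the primary C13 alcohol without breaking the C8–O bond, so C8 keeps its configuration and the silyl ether survives.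

Step 9
Reactants: 11 8α,13-diol
Product: 12 13,18-bis(tert-butyldimethylsilyloxy)-14,15,16-trinorlabdan-8α-ol
Conditions: TBSCl, imidazole, DMF, rt
Reagents that add atoms: tert-butyldimethylsilyl chloride, CC(C)(C)[Si](C)(C)Cl
Why: Silylation with TBSCl and imidazole is selective for the primary C13 hydroxyl because the hindered tertiary 8α-hydroxyl is inert under these conditions.

Step 10
Reactants: 12 bis-silyl ether
Product: 13 13,18-bis(tert-butyldimethylsilyloxy)-14,15,16-trinorlabdan-8α-yl acetate
Conditions: AcCl, N,N-dimethylaniline, CH2Cl2, 0 °C to rt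
Reagents that add atoms: acetyl chloride, CC(=O)Cl
Why: O-acylation of a hindered tertiary alcohol with acetyl chloride and a weak aniline base is the established way to acetylate 8α-hydroxylabdanes without dehydration, and since the bond forms at oxygen the C8 configuration is retained.

Step 11
Reactants: 13 tertiary acetate
Product: 14 8α-acetoxy-14,15,16-trinorlabdane-13,18-diol
Conditions: HF·pyridine, pyridine, THF, 0 °C to rt
Reagents that add atoms: none
Why: Fluoride-mediated desilylation with buffered HF·pyridine should remove both silyl ethers under weakly acidic conditions in which the tertiary acetate neither migrates nor eliminates.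

Step 12
Reactants: 14 acetoxy diol
Product: 15 8α-acetoxy-14,15,16-trinorlabdane-13,18-dial
Conditions: Dess–Martin periodinane, CH2Cl2, rt
Reagents that add atoms: none
Why: Dess–Martin oxidation converts both primary alcohols, including the neopentyl C18 carbinol, to aldehydes under near-neutral conditions that spare the tertiary acetate, and the C4 aldehyde cannot enolise.

Step 13
Reactants: 15 dialdehyde
Product: 16 8α-acetoxy-14,15,16-trinorlabdane-13,18-dioic acid (target CNP0196050.1)
Conditions: NaClO2, NaH2PO4, 2-methyl-2-butene, t-BuOH/H2O, rt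
Reagents that add atoms: sodium chlorite, [Na+].[O-]Cl=O
Why: The Pinnick chlorite oxidation takes both aldehydes to carboxylic acids at about pH 4 with 2-methyl-2-butene scavenging hypochlorous acid, conditions that should leave the tertiary acetate and all stereocentres untouched.

**Compound list**

1 | (2E,6E)-farnesyl bromide | CC(C)=CCC/C(C)=C/CC/C(C)=C/CBr | starting material
2 | tert-butyl acetate | CC(=O)OC(C)(C)C | starting material
3 | tert-butyl (4E,8E)-5,9,13-trimethyltetradeca-4,8,12-trienoate | CC(C)=CCC/C(C)=C/CC/C(C)=C/CCC(=O)OC(C)(C)C | intermediate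
4 | tert-butyl (4E,8E,12E)-5,9,13-trimethyl-14-oxotetradeca-4,8,12-trienoate (terminal enal, not isolated) | O=C/C(C)=C/CC/C(C)=C/CC/C(C)=C/CCC(=O)OC(C)(C)C | intermediate
5 | tert-butyl (4E,8E,12E)-14-hydroxy-5,9,13-trimethyltetradeca-4,8,12-trienoate | OC/C(C)=C/CC/C(C)=C/CC/C(C)=C/CCC(=O)OC(C)(C)C | intermediate
6 | tert-butyl (4E,8E,12S,13S)-12,13-epoxy-14-hydroxy-5,9,13-trimethyltetradeca-4,8-dienoate | OC[C@]1(C)O[C@H]1CC/C(C)=C/CC/C(C)=C/CCC(=O)OC(C)(C)C | intermediate
7 | tert-butyl (4E,8E,12S,13S)-14-(tert-butyldimethylsilyloxy)-12,13-epoxy-5,9,13-trimethyltetradeca-4,8-dienoate | CC(C)(C)[Si](C)(C)OC[C@]1(C)O[C@H]1CC/C(C)=C/CC/C(C)=C/CCC(=O)OC(C)(C)C | intermediate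
8 | 18-(tert-butyldimethylsilyloxy)-3β-hydroxy-14,15,16-trinorlabdan-13,8α-olide | O=C3O[C@]1(C)CC[C@@H]2[C@](C)(CC[C@H](O)[C@@]2(C)CO[Si](C)(C)C(C)(C)C)[C@H]1CC3 | intermediate
9 | 18-(tert-butyldimethylsilyloxy)-3β-[(imidazol-1-ylcarbonothioyl)oxy]-14,15,16-trinorlabdan-13,8α-olide | O=C3O[C@]1(C)CC[C@@H]2[C@](C)(CC[C@H](OC(=S)n4ccnc4)[C@@]2(C)CO[Si](C)(C)C(C)(C)C)[C@H]1CC3 | intermediate
10 | 18-(tert-butyldimethylsilyloxy)-14,15,16-trinorlabdan-13,8α-olide | O=C3O[C@]1(C)CC[C@@H]2[C@](C)(CCC[C@@]2(C)CO[Si](C)(C)C(C)(C)C)[C@H]1CC3 | intermediate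
11 | 18-(tert-butyldimethylsilyloxy)-14,15,16-trinorlabdane-8α,13-diol | O[C@]1(C)CC[C@@H]2[C@](C)(CCC[C@@]2(C)CO[Si](C)(C)C(C)(C)C)[C@H]1CCCO | intermediate
12 | 13,18-bis(tert-butyldimethylsilyloxy)-14,15,16-trinorlabdan-8α-ol | O[C@]1(C)CC[C@@H]2[C@](C)(CCC[C@@]2(C)CO[Si](C)(C)C(C)(C)C)[C@H]1CCCO[Si](C)(C)C(C)(C)C | intermediate
13 | 13,18-bis(tert-butyldimethylsilyloxy)-14,15,16-trinorlabdan-8α-yl acetate | CC(=O)O[C@]1(C)CC[C@@H]2[C@](C)(CCC[C@@]2(C)CO[Si](C)(C)C(C)(C)C)[C@H]1CCCO[Si](C)(C)C(C)(C)C | intermediate
14 | 8α-acetoxy-14,15,16-trinorlabdane-13,18-diol | CC(=O)O[C@]1(C)CC[C@@H]2[C@](C)(CCC[C@@]2(C)CO)[C@H]1CCCO | intermediate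
15 | 8α-acetoxy-14,15,16-trinorlabdane-13,18-dial | CC(=O)O[C@]1(C)CC[C@@H]2[C@](C)(CCC[C@@]2(C)C=O)[C@H]1CCC=O | intermediate
16 | 8α-acetoxy-14,15,16-trinorlabdane-13,18-dioic acid (CNP0196050.1) | CC(=O)O[C@]1(C)CC[C@@H]2[C@](C)(CCC[C@@]2(C)C(=O)O)[C@H]1CCC(=O)O | target

**Step count**

Total: 13 steps. Longest linear sequence: 13 steps (1 or 2 to 16; the route is fully linear).

**Steps most likely to fail**

Step 5 (cascade cyclisation). The cascade may stop after ring A, or the activated epoxide may rearrange by a 1,2-hydride shift to the C3 ketone. The C8 cation may also lose a proton instead of being captured, because the ester carbonyl is tied up by the Lewis acid. The electron-withdrawing silyloxymethyl group on the initiating carbon makes all three more likely. The fallback sets out from 7 and forms the same C4–C5 and C10–C9 bonds by a radical pathway. Cp2TiCl (trivalent titanium, generated from Cp2TiCl2 and Mn dust) in THF at rt should open the epoxide homolytically at C4, and the bicyclisation should end by loss of a hydrogen atom from C17 to give tert-butyl 18-(tert-butyldimethylsilyloxy)-3β-hydroxy-14,15,16-trinorlabd-8(17)-en-13-oate F1. The lactone ring is then closed in a separate operation: CF3SO3H (cat.) in CH2Cl2 at −40 °C protonates the exocyclic alkene in the Markovnikov sense, and the ester oxygen traps the C8 cation with loss of isobutene. This rejoins the route at 8.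

Step 2 (allylic oxidation). The oxidation may not discriminate between the terminal and the two internal trisubstituted alkenes and may over-oxidise, giving regioisomeric alcohols that are hard to separate. The fallback sets out from 3 and rebuilds the chain terminus instead of oxidising it. NBS in THF/H2O at 0 °C, selective for the terminal alkene of a polyprenyl chain in aqueous medium, should give the bromohydrin tert-butyl (4E,8E)-12-bromo-13-hydroxy-5,9,13-trimethyltetradeca-4,8-dienoate F2. K2CO3 in MeOH closes it to the racemic terminal epoxide tert-butyl (4E,8E)-12,13-epoxy-5,9,13-trimethyltetradeca-4,8-dienoate F3. HIO4 in THF/Et2O cleaves this to the trisnor aldehyde tert-butyl (4E,8E)-5,9-dimethyl-12-oxododeca-4,8-dienoate F4. An E-selective Wittig reaction with the stabilised ylide Ph3P=C(CH3)CHO in toluene at 90 °C then gives enal 4, which NaBH4 reduces to 5 as in the second stage of step 2.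

Step 6 (thioacylation). Thioacylation of the equatorial 3β-hydroxyl, flanked by the fully substituted C4 with its silyloxymethyl group, may be too slow, so that the radical deoxygenation cannot be started. The fallback sets out from 8 and removes the oxygen through the ketone. Dess–Martin oxidation should give 18-(tert-butyldimethylsilyloxy)-3-oxo-14,15,16-trinorlabdan-13,8α-olide F5. TsNHNH2 in EtOH with catalytic AcOH at reflux converts it to the 3-(p-toluenesulfonyl)hydrazone of that ketone F6. Reduction with catecholborane in CHCl3, followed by NaOAc at reflux (loss of sulfinate and N2), gives the C3 methylene compound and rejoins the route at 10.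

**Further compounds**

F1 | step 5 | tert-butyl 18-(tert-butyldimethylsilyloxy)-3β-hydroxy-14,15,16-trinorlabd-8(17)-en-13-oate | C=C1CC[C@@H]2[C@](C)(CC[C@H](O)[C@@]2(C)CO[Si](C)(C)C(C)(C)C)[C@H]1CCC(=O)OC(C)(C)C
F2 | step 2 | tert-butyl (4E,8E)-12-bromo-13-hydroxy-5,9,13-trimethyltetradeca-4,8-dienoate (racemic) | CC(C)(O)C(Br)CC/C(C)=C/CC/C(C)=C/CCC(=O)OC(C)(C)C
F3 | step 2 | tert-butyl (4E,8E)-12,13-epoxy-5,9,13-trimethyltetradeca-4,8-dienoate (racemic) | CC1(C)OC1CC/C(C)=C/CC/C(C)=C/CCC(=O)OC(C)(C)C
F4 | step 2 | tert-butyl (4E,8E)-5,9-dimethyl-12-oxododeca-4,8-dienoate | O=CCC/C(C)=C/CC/C(C)=C/CCC(=O)OC(C)(C)C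
F5 | step 6 | 18-(tert-butyldimethylsilyloxy)-3-oxo-14,15,16-trinorlabdan-13,8α-olide | O=C3O[C@]1(C)CC[C@@H]2[C@](C)(CCC(=O)[C@@]2(C)CO[Si](C)(C)C(C)(C)C)[C@H]1CC3
F6 | step 6 | 18-(tert-butyldimethylsilyloxy)-3-oxo-14,15,16-trinorlabdan-13,8α-olide 3-(p-toluenesulfonyl)hydrazone | O=C3O[C@]1(C)CC[C@@H]2[C@](C)(CCC(=NNS(=O)(=O)c4ccc(C)cc4)[C@@]2(C)CO[Si](C)(C)C(C)(C)C)[C@H]1CC3
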